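Everything rests on reading ring B, a 5-alkylresorcinol with oxygen on C1 and C3 and the carbinol chain on C5, as the dehydrogenated form of a 5-alkylcyclohexane-1,3-dione. The key step builds that carbocycle in one operation from an acyclic (E)-methyl enone, whose β-carbon already carries the silylated (R)-carbinol chain, and dimethyl malonate. A Michael addition forms C5–C6 and a Claisen closure forms C1–C2, so the meta relationship of chain and both oxygens is built in and not installed on an arene. Decarboxylation and dehydrogenation then give the arene. Both (R)-carbinols derive from (R)-1,2-epoxypentane; ring A is made separately by B-alkyl Suzuki coupling and attached as its acid chloride before a final hydrogenolysis.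

Key step: step 4

Remark: ring B is numbered as a benzene-1,3-diol (O on C1 and C3, chain on C5, C6 being the carbon that loses the ester); in the cyclohexane numbering of the key-step product the same two new bonds are C1–C6 and C2–C3. 8-Bromooct-1-ene, 7-bromohept-1-ene and 2-bromo-4,6-dimethoxybenzaldehyde are taken as catalogue compounds.

**Ring B fragment**

Step 1
Reactants: 1 (R)-1,2-epoxypentane [(R)-2-propyloxirane]; 2 8-bromooct-1-ene
Product: 4 (R)-tridec-12-en-4-ol, via oct-7-enylmagnesium bromide 3 (not isolated)
Conditions: 2, Mg, THF, rt to 40 °C; then CuI (10 mol%), 1, THF, −30 to 0 °C; aqueous work-up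
Reagents that add atoms: none
Why: Copper-catalysed Grignard opening of a terminal epoxide is an SN2 attack at the unsubstituted CH2, so no bond to the stereocentre is touched and the carbinol keeps the (R) configuration of 1 (the new chain outranks propyl just as the ring CH2O did).

Step 2
Reactants: 4 (R)-tridec-12-en-4-ol
Product: 5 (R)-tert-butyldimethyl(tridec-12-en-4-yloxy)silane
Conditions: TBSCl, imidazole, DMF, rt
Reagents that add atoms: tert-butyldimethylsilyl chloride, CC(C)(C)[Si](C)(C)Cl
Why: Imidazole-promoted silylation of a secondary alcohol gives an ether that is inert to ruthenium carbenes, methoxide and hydroxide and, unlike an ester, cannot be cleaved or transferred in step 4.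

Step 3
Reactants: 5 (R)-tert-butyldimethyl(tridec-12-en-4-yloxy)silane; 6 but-3-en-2-one (methyl vinyl ketone)
Product: 7 (R,E)-12-(tert-butyldimethylsilyloxy)pentadec-3-en-2-one
Conditions: 6 (3 equiv), second-generation Hoveyda–Grubbs catalyst (3 mol%), CH2Cl2, 40 °C
Reagents that add atoms: none
Why: Olefin cross-metathesis of a terminal alkene with an electron-poor vinyl ketone favours the cross product because the enone hardly homodimerises, and it should deliver the conjugated (E)-enone under thermodynamic control with loss of ethylene.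

Step 4
Reactants: 7 (R,E)-12-(tert-butyldimethylsilyloxy)pentadec-3-en-2-one; 8 dimethyl malonate
Product: 10 methyl 2,4-dioxo-6-[(R)-8-(tert-butyldimethylsilyloxy)undecyl]cyclohexane-1-carboxylate (ring stereocentres uncontrolled), via open-chain Michael adduct 9 (not isolated)
Conditions: NaOMe (1.2 equiv), MeOH, reflux; then cold 1 M HCl to pH 4
Reagents that add atoms: none
Why: Sodiomalonate adds in a Michael reaction to the β-carbon (C4) of enone 7 to give 9, and under the equilibrating methoxide conditions the enolate on the methyl side of the ketone attacks one malonate ester carbonyl in a Claisen (Dieckmann-type) acyl substitution that expels methoxide. The closest known reaction is the Michael–Claisen annulation of alk-3-en-2-ones with malonates that leads to dimedone and to the cyclohexane-1,3-dione precursors of 5-alkylresorcinols. The carbocycle closes in a 6-(enolendo)-exo-trig mode, both enolate carbons lying in the new ring and the ester C=O outside it. The two ring stereocentres of 10 (C1 and C6) form without any need for control, since both are erased by decarboxylation and aromatisation, while the silyloxy carbinol is remote, not enolisable and stays (R). Only regiochemistry is required and the substrate supplies it: the malonate can attack only the β-carbon, the alternative C3 enolate could close only a four-membered ring, and the product leaves every equilibrium as its stabilised β-diketone enolate.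

Step 5
Reactants: 10 methyl 2,4-dioxo-6-[(R)-8-(tert-butyldimethylsilyloxy)undecyl]cyclohexane-1-carboxylate
Product: 12 5-[(R)-8-(tert-butyldimethylsilyloxy)undecyl]cyclohexane-1,3-dione, via the 2,4-dioxocyclohexane-1-carboxylic acid 11 (not isolated)
Conditions: 2 M NaOH (aq), MeOH/THF, 65 °C; cool, 1 M HCl to pH 3–4, then 50 °C
Reagents that add atoms: none
Why: Saponification followed by decarboxylation of the β-keto acid through the usual cyclic transition state (the dimedone work-up) removes the ester carbon, and at pH 3–4 with gentle warming the secondary silyl ether should survive.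

Step 6
Reactants: 12 5-[(R)-8-(tert-butyldimethylsilyloxy)undecyl]cyclohexane-1,3-dione
Product: 13 5-[(R)-8-(tert-butyldimethylsilyloxy)undecyl]benzene-1,3-diol
Conditions: 10% Pd/C, mesitylene, reflux (165 °C), N2 sweep
Reagents that add atoms: none
Why: Catalytic dehydrogenation of a cyclohexane-1,3-dione to a resorcinol over palladium is a known aromatisation driven by the gain of aromaticity and the removal of H2, and the silyl ether with its remote, unactivated carbinol carbon should not be engaged.

Step 7
Reactants: 13 5-[(R)-8-(tert-butyldimethylsilyloxy)undecyl]benzene-1,3-diol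
Product: 14 1,3-bis(benzyloxy)-5-[(R)-8-(tert-butyldimethylsilyloxy)undecyl]benzene
Conditions: BnBr (2.5 equiv), K2CO3, DMF, rt
Reagents that add atoms: benzyl bromide, BrCc1ccccc1
Why: Williamson O-alkylation of both phenoxides by benzyl bromide under carbonate in DMF, conditions to which the silyl ether is stable.

Step 8
Reactants: 14 1,3-bis(benzyloxy)-5-[(R)-8-(tert-butyldimethylsilyloxy)undecyl]benzene
Product: 15 (R)-11-[3,5-bis(benzyloxy)phenyl]undecan-4-ol
Conditions: TBAF, THF, rt; aqueous work-up
Reagents that add atoms: none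
Why: Fluoride-induced desilylation breaks only the Si–O bond, so the carbinol is freed with retention of its (R) configuration while the aryl benzyl ethers are inert to fluoride.

**Ring A fragment**

Step 9
Reactants: 1 (R)-1,2-epoxypentane; 16 7-bromohept-1-ene
Product: 18 (R)-dodec-11-en-4-ol, via hept-6-enylmagnesium bromide 17 (not isolated)
Conditions: 16, Mg, THF, rt to 40 °C; then CuI (10 mol%), 1, THF, −30 to 0 °C; aqueous work-up
Reagents that add atoms: none
Why: The same copper-catalysed SN2 Grignard opening of the epoxide CH2 as in step 1, now with the seven-carbon alkenyl reagent, leaves the stereocentre untouched and (R).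

Step 10
Reactants: 18 (R)-dodec-11-en-4-ol
Product: 19 (R)-dodec-11-en-4-yl acetate
Conditions: Ac2O, pyridine, DMAP (cat.), CH2Cl2, rt
Reagents that add atoms: acetic anhydride, CC(=O)OC(C)=O
Why: DMAP-catalysed acetylation reacts only at the O–H bond, so the acetate that the target carries is installed with retention.

Step 11
Reactants: 20 2-bromo-4,6-dimethoxybenzaldehyde
Product: 21 2-bromo-6-hydroxy-4-methoxybenzaldehyde
Conditions: BCl3 (1.2 equiv), CH2Cl2, −78 to 0 °C; H2O
Reagents that add atoms: none
Why: Chelation-directed Lewis-acid ether cleavage, in which BCl3 bridges the formyl oxygen and the ortho methoxy group and removes only that methyl, leaves the para methoxy group of ring A in place.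

Step 12
Reactants: 21 2-bromo-6-hydroxy-4-methoxybenzaldehyde
Product: 22 2-(benzyloxy)-6-bromo-4-methoxybenzaldehyde
Conditions: BnBr, K2CO3, DMF, rt to 50 °C
Reagents that add atoms: benzyl bromide, BrCc1ccccc1
Why: Williamson benzylation of the chelated phenol, with a non-enolisable aldehyde and an aryl bromide that are both inert to carbonate.

Step 13
Reactants: 19 (R)-dodec-11-en-4-yl acetate; 22 2-(benzyloxy)-6-bromo-4-methoxybenzaldehyde
Product: 24 (R)-12-[3-(benzyloxy)-2-formyl-5-methoxyphenyl]dodecan-4-yl acetate, via B-alkyl-9-BBN adduct 23 (not isolated)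
Conditions: 19, 9-BBN, THF, 0 °C to rt; then 22, PdCl2(dppf) (5 mol%), K3PO4 (aq), DMF, 50 °C
Reagents that add atoms: none
Why: B-alkyl Suzuki–Miyaura coupling, in which anti-Markovnikov hydroboration of the terminal alkene is much faster than any reduction of the acetate and the phosphate-activated borate transfers its primary alkyl group to the arylpalladium bromide formed by oxidative addition to zerovalent palladium next to the formyl group; the stereocentre is remote.

Step 14
Reactants: 24 (R)-12-[3-(benzyloxy)-2-formyl-5-methoxyphenyl]dodecan-4-yl acetate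
Product: 25 2-[(R)-9-acetoxydodecyl]-6-(benzyloxy)-4-methoxybenzoic acid
Conditions: NaClO2, NaH2PO4, 2-methylbut-2-ene, t-BuOH/H2O, rt
Reagents that add atoms: sodium chlorite, [Na+].[O-]Cl=O
Why: Pinnick oxidation converts the non-enolisable aryl aldehyde to the acid under buffered conditions that spare the acetate and the benzyl ether, the alkene scavenger removing HOCl before it can chlorinate the electron-rich ring.

**Union and deprotection**

Step 15
Reactants: 25 2-[(R)-9-acetoxydodecyl]-6-(benzyloxy)-4-methoxybenzoic acid; 15 (R)-11-[3,5-bis(benzyloxy)phenyl]undecan-4-ol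
Product: 27 (R)-11-[3,5-bis(benzyloxy)phenyl]undecan-4-yl 2-[(R)-9-acetoxydodecyl]-6-(benzyloxy)-4-methoxybenzoate, via acid chloride 26 (not isolated)
Conditions: 25, (COCl)2, DMF (cat.), CH2Cl2, 0 °C to rt; evaporate; then 15, Et3N, DMAP, CH2Cl2, rt to 40 °C
Reagents that add atoms: none
Why: Acid chloride formation by Vilsmeier activation followed by DMAP-catalysed acylation forms the hindered aryl ester at the acyl carbon, so the C–O bond of the carbinol in 15 is not broken and its (R) configuration is retained, while the acetate and benzyl ethers are inert.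

Step 16
Reactants: 27 (R)-11-[3,5-bis(benzyloxy)phenyl]undecan-4-yl 2-[(R)-9-acetoxydodecyl]-6-(benzyloxy)-4-methoxybenzoate
Product: 28 5'-methoxy-integracin A, (R)-11-(3,5-dihydroxyphenyl)undecan-4-yl 2-[(R)-9-acetoxydodecyl]-6-hydroxy-4-methoxybenzoate
Conditions: H2 (1 atm), 10% Pd/C, EtOAc, rt
Reagents that add atoms: none
Why: Palladium-catalysed hydrogenolysis cleaves only the three benzylic C–O bonds of the aryl benzyl ethers, since the acetate, the aryl ester of a non-benzylic secondary alcohol and the methyl ether offer no hydrogenolysable bond, and both stereocentres stay (R).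

**Compound list**

1 | (R)-1,2-epoxypentane | CCC[C@@H]1CO1 | starting material
2 | 8-bromooct-1-ene | C=CCCCCCCBr | starting material
3 | oct-7-enylmagnesium bromide | C=CCCCCCC[Mg]Br | intermediate
4 | (R)-tridec-12-en-4-ol | C=CCCCCCCC[C@@H](CCC)O | intermediate
5 | (R)-tert-butyldimethyl(tridec-12-en-4-yloxy)silane | C=CCCCCCCC[C@@H](CCC)O[Si](C)(C)C(C)(C)C | intermediate
6 | but-3-en-2-one (methyl vinyl ketone) | CC(=O)C=C | starting material
7 | (R,E)-12-(tert-butyldimethylsilyloxy)pentadec-3-en-2-one | CC(=O)/C=C/CCCCCCC[C@@H](CCC)O[Si](C)(C)C(C)(C)C | intermediate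
8 | dimethyl malonate | COC(=O)CC(=O)OC | starting material
9 | dimethyl 2-[(12R)-12-(tert-butyldimethylsilyloxy)-2-oxopentadecan-4-yl]propanedioate (Michael adduct, C4 uncontrolled) | COC(=O)C(C(=O)OC)C(CC(C)=O)CCCCCCC[C@@H](CCC)O[Si](C)(C)C(C)(C)C | intermediate
10 | methyl 2,4-dioxo-6-[(R)-8-(tert-butyldimethylsilyloxy)undecyl]cyclohexane-1-carboxylate (ring stereocentres undefined) | COC(=O)C1C(CCCCCCC[C@@H](CCC)O[Si](C)(C)C(C)(C)C)CC(=O)CC1=O | intermediate
11 | 2,4-dioxo-6-[(R)-8-(tert-butyldimethylsilyloxy)undecyl]cyclohexane-1-carboxylic acid | OC(=O)C1C(CCCCCCC[C@@H](CCC)O[Si](C)(C)C(C)(C)C)CC(=O)CC1=O | intermediate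
12 | 5-[(R)-8-(tert-butyldimethylsilyloxy)undecyl]cyclohexane-1,3-dione | O=C1CC(=O)CC(CCCCCCC[C@@H](CCC)O[Si](C)(C)C(C)(C)C)C1 | intermediate
13 | 5-[(R)-8-(tert-butyldimethylsilyloxy)undecyl]benzene-1,3-diol | Oc1cc(O)cc(CCCCCCC[C@@H](CCC)O[Si](C)(C)C(C)(C)C)c1 | intermediate
14 | 1,3-bis(benzyloxy)-5-[(R)-8-(tert-butyldimethylsilyloxy)undecyl]benzene | c1ccccc1COc1cc(OCc2ccccc2)cc(CCCCCCC[C@@H](CCC)O[Si](C)(C)C(C)(C)C)c1 | intermediate
15 | (R)-11-[3,5-bis(benzyloxy)phenyl]undecan-4-ol | c1ccccc1COc1cc(OCc2ccccc2)cc(CCCCCCC[C@@H](CCC)O)c1 | intermediate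
16 | 7-bromohept-1-ene | C=CCCCCCBr | starting material
17 | hept-6-enylmagnesium bromide | C=CCCCCC[Mg]Br | intermediate
18 | (R)-dodec-11-en-4-ol | C=CCCCCCC[C@@H](CCC)O | intermediate
19 | (R)-dodec-11-en-4-yl acetate | C=CCCCCCC[C@@H](CCC)OC(C)=O | intermediate
20 | 2-bromo-4,6-dimethoxybenzaldehyde | COc1cc(Br)c(C=O)c(OC)c1 | starting material
21 | 2-bromo-6-hydroxy-4-methoxybenzaldehyde | COc1cc(O)c(C=O)c(Br)c1 | intermediate
22 | 2-(benzyloxy)-6-bromo-4-methoxybenzaldehyde | COc1cc(Br)c(C=O)c(OCc2ccccc2)c1 | intermediate
23 | (R)-12-(9-borabicyclo[3.3.1]nonan-9-yl)dodecan-4-yl acetate | CCC[C@H](CCCCCCCCB1C2CCCC1CCC2)OC(C)=O | intermediate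
24 | (R)-12-[3-(benzyloxy)-2-formyl-5-methoxyphenyl]dodecan-4-yl acetate | CCC[C@H](CCCCCCCCc1cc(OC)cc(OCc2ccccc2)c1C=O)OC(C)=O | intermediate
25 | 2-[(R)-9-acetoxydodecyl]-6-(benzyloxy)-4-methoxybenzoic acid | CCC[C@H](CCCCCCCCc1cc(OC)cc(OCc2ccccc2)c1C(=O)O)OC(C)=O | intermediate
26 | 2-[(R)-9-acetoxydodecyl]-6-(benzyloxy)-4-methoxybenzoyl chloride | CCC[C@H](CCCCCCCCc1cc(OC)cc(OCc2ccccc2)c1C(=O)Cl)OC(C)=O | intermediate
27 | (R)-11-[3,5-bis(benzyloxy)phenyl]undecan-4-yl 2-[(R)-9-acetoxydodecyl]-6-(benzyloxy)-4-methoxybenzoate | CCC[C@H](CCCCCCCCc1cc(OC)cc(OCc2ccccc2)c1C(=O)O[C@H](CCC)CCCCCCCc1cc(OCc2ccccc2)cc(OCc2ccccc2)c1)OC(C)=O | intermediate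
28 | 5'-methoxy-integracin A | CCC[C@H](CCCCCCCCc1cc(OC)cc(O)c1C(=O)O[C@H](CCC)CCCCCCCc1cc(O)cc(O)c1)OC(C)=O | target

**Step count and risks**

Total step count: 16. Longest linear sequence: 10 steps (steps 1–8, 15, 16, from epoxide 1 through ring B).

Steps most likely to fail:

1. Step 6 (aromatisation). The dehydrogenation may stall, or hydrogen may be transferred between dione molecules so that part of the material is reduced and dehydrated to a monophenol; prolonged heating may also erode the silyl ether. The fallback sets out from 12 and comes back at 14. Mitsunobu O-benzylation of the vinylogous acid 12 (BnOH, PPh3, DIAD, THF) would give 3-(benzyloxy)-5-[(R)-8-(tert-butyldimethylsilyloxy)undecyl]cyclohex-2-en-1-one F1. Kinetic deprotonation at C6 with LDA (THF, −78 °C) and trapping with PhSeCl, anti to the C5 chain, would give 3-(benzyloxy)-5-[(R)-8-(tert-butyldimethylsilyloxy)undecyl]-6-(phenylselanyl)cyclohex-2-en-1-one F2. Oxidation with H2O2 and pyridine would trigger selenoxide syn-elimination toward C5, and the dienone would tautomerise to 3-(benzyloxy)-5-[(R)-8-(tert-butyldimethylsilyloxy)undecyl]phenol F3. Benzylation of the remaining phenol (BnBr, K2CO3, DMF) then gives 14.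

2. Step 15 (ester formation). Acylation of a secondary alcohol by a benzoyl chloride flanked by two ortho substituents may be too slow, so that the acid chloride is consumed by anhydride formation or by loss of its ortho benzyl group. The fallback sets out from 15 and comes back at 27; it makes the alcohol the electrophile and the hindered carboxylate the nucleophile. Mitsunobu inversion of 15 with 4-nitrobenzoic acid (PPh3, DIAD, THF) would give (S)-11-[3,5-bis(benzyloxy)phenyl]undecan-4-yl 4-nitrobenzoate F4. Methanolysis (K2CO3, MeOH) would give (S)-11-[3,5-bis(benzyloxy)phenyl]undecan-4-ol F5. A second Mitsunobu reaction of the (S)-alcohol with acid 25 (PPh3, DIAD, toluene) would form the ester with inversion and so reach 27 with the (R) carbinol.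

3. Step 13 (B-alkyl Suzuki coupling). Residual B–H may reduce the formyl group, the alkylborane may be lost by protodeboronation or β-hydride elimination before transmetallation, and the aqueous base may partly hydrolyse the acetate. The fallback sets out from 19 and 22 and comes back at 24. A Heck arylation (Pd(OAc)2, P(o-tol)3, Et3N, DMF, 100 °C) would give mainly (R,E)-12-[3-(benzyloxy)-2-formyl-5-methoxyphenyl]dodec-11-en-4-yl acetate F6, together with double-bond isomers that converge in the next operation and a minor branched isomer to be removed by chromatography. Diimide, generated from dipotassium azodicarboxylate and acetic acid in methanol, would then saturate the alkene without touching the benzyl ether, the aldehyde or the acetate, giving 24.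

Further compounds
F1 | step 6 | 3-(benzyloxy)-5-[(R)-8-(tert-butyldimethylsilyloxy)undecyl]cyclohex-2-en-1-one | O=C1C=C(OCc2ccccc2)CC(CCCCCCC[C@@H](CCC)O[Si](C)(C)C(C)(C)C)C1
F2 | step 6 | 3-(benzyloxy)-5-[(R)-8-(tert-butyldimethylsilyloxy)undecyl]-6-(phenylselanyl)cyclohex-2-en-1-one | O=C1C=C(OCc2ccccc2)CC(CCCCCCC[C@@H](CCC)O[Si](C)(C)C(C)(C)C)C1[Se]c1ccccc1
F3 | step 6 | 3-(benzyloxy)-5-[(R)-8-(tert-butyldimethylsilyloxy)undecyl]phenol | Oc1cc(OCc2ccccc2)cc(CCCCCCC[C@@H](CCC)O[Si](C)(C)C(C)(C)C)c1
F4 | step 15 | (S)-11-[3,5-bis(benzyloxy)phenyl]undecan-4-yl 4-nitrobenzoate | c1ccccc1COc1cc(OCc2ccccc2)cc(CCCCCCC[C@H](CCC)OC(=O)c2ccc(cc2)[N+](=O)[O-])c1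
F5 | step 15 | (S)-11-[3,5-bis(benzyloxy)phenyl]undecan-4-ol | c1ccccc1COc1cc(OCc2ccccc2)cc(CCCCCCC[C@H](CCC)O)c1
F6 | step 13 | (R,E)-12-[3-(benzyloxy)-2-formyl-5-methoxyphenyl]dodec-11-en-4-yl acetate | CCC[C@H](CCCCCC/C=C/c1cc(OC)cc(OCc2ccccc2)c1C=O)OC(C)=O
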